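**Retrosynthetic overview**

1. Last events: kinetic protonation sets the furyl-bearing lactone α-carbon and the silyl ether is removed; before that the ten-membered lactone is closed by macrolactonisation of a hydroxy acid (last ring formed).
2. The hydroxy acid comes from retro-Claisen opening of a 2-acylcyclopentanone cis-fused to the γ-lactone: a temporary cyclopentanone whose carbonyl carbon becomes the carbonyl carbon of the ring ester.
3. Key disconnection: the γ-lactone is cut at its O–CH bond and at its CH–CH(furyl) bond into a 2-furylacetic acid (C,O-dinucleophile), (R)-4-silyloxycyclopent-2-enone (cyclopentadienone equivalent) and a 4-silyloxypentanal, joined in one three-component operation (first rings: γ-lactone on the temporary cyclopentanone).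
4. Enabling feature: the two adjacent fusion carbons of the γ-lactone (CH–O and CH–C) each carry a ring CH2 that leads to a carbonyl carbon of the ten-membered ring (ester C=O and ketone C=O). Bonding the ester carbonyl carbon to the ketone-side CH2 folds these five carbons into a cyclopentanone in which both fusion carbons are β-carbons of a cross-conjugated dienone, and a fused five-membered ring can only be cis.
5. Both (R)-carbinols enter early (ketoreductase; commercial (R)-hex-5-en-2-ol).

Key step: step 7

Remark: the furyl-bearing lactone carbon is epimerisable under base, so the intermediates between the key step and the macrolactone are drawn as the trans (exo) epimer expected at equilibrium; the late kinetic protonation converges either epimer to the cis configuration of the target.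

**Route**

Step 1
Reactants: 1 methyl 2-(furan-2-yl)acetate; 2 but-3-en-2-one (methyl vinyl ketone)
Product: 3 methyl 2-[5-(3-oxobutyl)furan-2-yl]acetate
Conditions: Sc(OTf)3 (5 mol %), MeCN, 0 °C → rt
Reagents that add atoms: none
Why: Friedel–Crafts-type conjugate alkylation, in which the 2-substituted furan attacks the Lewis-acid-activated enone through its free α-position (C5), the most nucleophilic ring carbon left.

Step 2
Reactants: 3 methyl 2-[5-(3-oxobutyl)furan-2-yl]acetate
Product: 4 methyl 2-{5-[(3R)-3-hydroxybutyl]furan-2-yl}acetate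
Conditions: (R)-selective ketoreductase (NADPH-dependent alcohol dehydrogenase), NADP+ (cat.), i-PrOH, phosphate buffer pH 7, 30 °C
Reagents that add atoms: none
Why: Enzymatic ketone reduction with isopropanol recycling should deliver hydride to one face of the methyl ketone (anti-Prelog enzyme) and set the (R)-carbinol of the side chain, while the ester is inert at neutral pH.

Step 3
Reactants: 4 methyl 2-{5-[(3R)-3-hydroxybutyl]furan-2-yl}acetate
Product: 5 methyl 2-{5-[(3R)-3-(tert-butyldimethylsilyloxy)butyl]furan-2-yl}acetate
Conditions: TBSCl, imidazole, DMF, rt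
Reagents that add atoms: tert-butyldimethylsilyl chloride, CC(C)(C)[Si](C)(C)Cl
Why: Corey silylation protects the side-chain carbinol for the strongly basic key step and keeps it distinct from the second carbinol until the end.

Step 4
Reactants: 5 methyl 2-{5-[(3R)-3-(tert-butyldimethylsilyloxy)butyl]furan-2-yl}acetate
Product: 6 2-{5-[(3R)-3-(tert-butyldimethylsilyloxy)butyl]furan-2-yl}acetic acid
Conditions: LiOH, THF/H2O, 0 °C → rt; then 1 M HCl to pH 3
Reagents that add atoms: lithium hydroxide, [Li+].[OH-]
Why: Saponification gives the free acid needed as the C,O-dinucleophile; the silyl ether and the furan are stable to cold LiOH.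

Step 5
Reactants: 7 (2R)-hex-5-en-2-ol
Product: 8 triethyl[(2R)-hex-5-en-2-yloxy]silane
Conditions: TESCl, imidazole, CH2Cl2, 0 °C
Reagents that add atoms: triethylsilyl chloride, CC[Si](Cl)(CC)CC
Why: Silylation with the more labile triethylsilyl group lets this carbinol be released later in the presence of the tert-butyldimethylsilyl ether.

Step 6
Reactants: 8 triethyl[(2R)-hex-5-en-2-yloxy]silane
Product: 9 (4R)-4-(triethylsilyloxy)pentanal
Conditions: O3, CH2Cl2, −78 °C; then PPh3
Reagents that add atoms: ozone, [O-][O+]=O
Why: Ozonolysis with reductive work-up cleaves the terminal alkene to the aldehyde without touching the carbinol stereocentre or the silyl ether.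

Step 7
Reactants: 6 2-{5-[(3R)-3-(tert-butyldimethylsilyloxy)butyl]furan-2-yl}acetic acid; 10 (4R)-4-(tert-butyldimethylsilyloxy)cyclopent-2-en-1-one; 9 (4R)-4-(triethylsilyloxy)pentanal
Product: 15 (3R,3aS,6aS)-3-{5-[(3R)-3-(tert-butyldimethylsilyloxy)butyl]furan-2-yl}-4-[(4R)-1-hydroxy-4-(triethylsilyloxy)pentyl]hexahydro-2H-cyclopenta[b]furan-2,5-dione, via dilithium enediolate 11 (not isolated), via Michael enolate 12 (not isolated), via aldol keto acid 13 (not isolated), via enone acid 14 (not isolated)
Conditions: LDA (2.1 equiv), THF, −78 → 0 °C; 10, −78 °C; 9, −78 °C; AcOH; then DBU, 0 °C → rt; AcOH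
Reagents that add atoms: none
Why: Proposed new method: the dilithium enediolate 11 adds through carbon to the β-carbon of enone 10 anti to the silyloxy group, the regiodefined lithium enolate 12 is captured by aldehyde 9 (aldol) before it can equilibrate, and after the AcOH quench DBU eliminates silanol from the β-silyloxy ketone 13 to give enone 14, whose carboxylic acid adds to the new β-carbon (oxa-Michael). The closest known reaction types are the three-component conjugate addition/aldol coupling of stabilised carbanions with 4-silyloxycyclopent-2-enones from prostaglandin synthesis, the addition–elimination behaviour that makes these enones cyclopentadienone equivalents, and the lactonisation of (4-oxocyclopent-2-enyl)acetic acids; new is their use in one flask with a carboxylic acid dianion as the C,O-dinucleophile. Only the γ-lactone is closed, by 5-exo-trig attack of the carboxylate oxygen, and on the five-membered ring it can only be cis-fused. The fusion carbon that receives carbon is set by the (R)-silyloxy stereocentre (anti addition) and the fusion carbon that receives oxygen follows from the cis fusion; the furyl-bearing centre should settle under DBU as the exo epimer and is reset in step 12, and the two aldol-derived centres are left undefined because steps 8 and 9 clear them. The step needs 1,4- over 1,2-addition and a kinetic enolate trap, which the soft, doubly stabilised furfuryl-type carbanion and the fast aldol at −78 °C should provide.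

Step 8
Reactants: 15 (3R,3aS,6aS)-3-{5-[(3R)-3-(tert-butyldimethylsilyloxy)butyl]furan-2-yl}-4-[(4R)-1-hydroxy-4-(triethylsilyloxy)pentyl]hexahydro-2H-cyclopenta[b]furan-2,5-dione
Product: 16 (3R,3aS,6aS)-3-{5-[(3R)-3-(tert-butyldimethylsilyloxy)butyl]furan-2-yl}-4-[(4R)-4-(triethylsilyloxy)pentanoyl]hexahydro-2H-cyclopenta[b]furan-2,5-dione
Conditions: Dess–Martin periodinane, pyridine, CH2Cl2, 0 °C → rt
Reagents that add atoms: none
Why: Dess–Martin oxidation of the aldol carbinol gives the enolised 1,3-diketone and thereby clears the two undefined stereocentres next to it.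

Step 9
Reactants: 16 (3R,3aS,6aS)-3-{5-[(3R)-3-(tert-butyldimethylsilyloxy)butyl]furan-2-yl}-4-[(4R)-4-(triethylsilyloxy)pentanoyl]hexahydro-2H-cyclopenta[b]furan-2,5-dione
Product: 18 2-[(2S,3S,4R)-4-{5-[(3R)-3-(tert-butyldimethylsilyloxy)butyl]furan-2-yl}-5-oxo-3-[(5R)-2-oxo-5-(triethylsilyloxy)hexyl]oxolan-2-yl]acetic acid, via dilithium hydroxy dicarboxylate 17 (not isolated)
Conditions: LiOH, THF/H2O, 0 °C → rt; then 1 M HCl to pH 3, 0 °C
Reagents that add atoms: lithium hydroxide, [Li+].[OH-]
Why: Retro-Claisen cleavage, in which hydroxide adds to the strained ring carbonyl of the 2-acylcyclopentanone and the ring C–C bond breaks toward the ketone enolate, so the ring carbonyl becomes the carboxylic acid and the acyl group the ketone; the γ-lactone that opens to 17 re-closes on acidification with the fusion C–O bond untouched, and the stable diketonate suppresses enolisation toward the oxygen-bearing carbon.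

Step 10
Reactants: 18 2-[(2S,3S,4R)-4-{5-[(3R)-3-(tert-butyldimethylsilyloxy)butyl]furan-2-yl}-5-oxo-3-[(5R)-2-oxo-5-(triethylsilyloxy)hexyl]oxolan-2-yl]acetic acid
Product: 19 2-[(2S,3S,4R)-4-{5-[(3R)-3-(tert-butyldimethylsilyloxy)butyl]furan-2-yl}-3-[(5R)-5-hydroxy-2-oxohexyl]-5-oxooxolan-2-yl]acetic acid
Conditions: AcOH/THF/H2O, rt
Reagents that add atoms: none
Why: Mild aqueous acid cleaves the secondary triethylsilyl ether much faster than the tert-butyldimethylsilyl ether, freeing only the carbinol needed for ring closure.

Step 11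
Reactants: 19 2-[(2S,3S,4R)-4-{5-[(3R)-3-(tert-butyldimethylsilyloxy)butyl]furan-2-yl}-3-[(5R)-5-hydroxy-2-oxohexyl]-5-oxooxolan-2-yl]acetic acid
Product: 20 O-tert-butyldimethylsilyl ether of the lactone α-epimer of cordycicadin B (furyl trans to the neighbouring ring CH2)
Conditions: MNBA (2-methyl-6-nitrobenzoic anhydride), DMAP, CH2Cl2, rt, slow addition (1 mM)
Reagents that add atoms: none
Why: Shiina macrolactonisation (mixed anhydride, DMAP acyl transfer) at high dilution and room temperature should close the ten-membered lactone as in other decanolide syntheses, helped by the cis-lactone that holds both arms on one face and by the sp2 ketone in the chain.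

Step 12
Reactants: 20 O-tert-butyldimethylsilyl ether of the lactone α-epimer of cordycicadin B
Product: 22 O-tert-butyldimethylsilyl ether of cordycicadin B, via lithium lactone enolate 21 (not isolated)
Conditions: LiHMDS (1.05 equiv), THF, −78 °C; then 2,6-di-tert-butyl-4-methylphenol, −78 °C; AcOH
Reagents that add atoms: none
Why: LiHMDS removes the most acidic proton (α to the lactone carbonyl and to the furan) and the bulky phenol protonates the planar enolate from the open convex face anti to the neighbouring ring CH2 (kinetic protonation), which should place the furyl group cis to it as in the target whichever epimer entered.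

Step 13
Reactants: 22 O-tert-butyldimethylsilyl ether of cordycicadin B
Product: 23 cordycicadin B
Conditions: HF·pyridine, pyridine, THF, 0 °C → rt
Reagents that add atoms: none
Why: Buffered HF·pyridine cleaves the silyl ether under non-basic conditions, so the base-labile lactone α-centre and the β-acyloxy ester should not be disturbed.

**Compound list**

1 | methyl 2-(furan-2-yl)acetate | COC(=O)Cc1ccco1 | starting material
2 | but-3-en-2-one (methyl vinyl ketone) | CC(=O)C=C | starting material
3 | methyl 2-[5-(3-oxobutyl)furan-2-yl]acetate | CC(=O)CCc1ccc(CC(=O)OC)o1 | intermediate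
4 | methyl 2-{5-[(3R)-3-hydroxybutyl]furan-2-yl}acetate | C[C@@H](O)CCc1ccc(CC(=O)OC)o1 | intermediate
5 | methyl 2-{5-[(3R)-3-(tert-butyldimethylsilyloxy)butyl]furan-2-yl}acetate | C[C@@H](O[Si](C)(C)C(C)(C)C)CCc1ccc(CC(=O)OC)o1 | intermediate
6 | 2-{5-[(3R)-3-(tert-butyldimethylsilyloxy)butyl]furan-2-yl}acetic acid | C[C@@H](O[Si](C)(C)C(C)(C)C)CCc1ccc(CC(=O)O)o1 | intermediate
7 | (2R)-hex-5-en-2-ol | C[C@@H](O)CCC=C | starting material
8 | triethyl[(2R)-hex-5-en-2-yloxy]silane | C[C@@H](O[Si](CC)(CC)CC)CCC=C | intermediate
9 | (4R)-4-(triethylsilyloxy)pentanal | C[C@@H](O[Si](CC)(CC)CC)CCC=O | intermediate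
10 | (4R)-4-(tert-butyldimethylsilyloxy)cyclopent-2-en-1-one | O=C1C=C[C@H](O[Si](C)(C)C(C)(C)C)C1 | starting material
11 | dilithium enediolate of acid 6 | [Li+].[Li+].C[C@@H](O[Si](C)(C)C(C)(C)C)CCc1ccc(C=C([O-])[O-])o1 | intermediate
12 | dilithium Michael adduct: cyclopentanone enolate carrying the furylacetate carboxylate on the ring carbon next to, and trans to, the silyloxy-bearing carbon | [Li+].[Li+].[O-]C1=C[C@@H](C(C(=O)[O-])c2ccc(CC[C@@H](C)O[Si](C)(C)C(C)(C)C)o2)[C@H](O[Si](C)(C)C(C)(C)C)C1 | intermediate
13 | aldol keto acid: 3-oxocyclopentane with CH(furyl)CO2H at C1, the 1-hydroxy-4-(triethylsilyloxy)pentyl group at C2 and the silyloxy group at C5 (trans to the C1 substituent); mixture at C2, at the carbinol carbon and at the furyl-bearing carbon | O=C1C(C(O)CC[C@@H](C)O[Si](CC)(CC)CC)[C@@H](C(C(=O)O)c2ccc(CC[C@@H](C)O[Si](C)(C)C(C)(C)C)o2)[C@H](O[Si](C)(C)C(C)(C)C)C1 | intermediate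
14 | enone acid: 4-substituted cyclopent-2-enone formed from 13 by loss of silanol | O=C1C(C(O)CC[C@@H](C)O[Si](CC)(CC)CC)[C@@H](C(C(=O)O)c2ccc(CC[C@@H](C)O[Si](C)(C)C(C)(C)C)o2)C=C1 | intermediate
15 | (3R,3aS,6aS)-3-{5-[(3R)-3-(tert-butyldimethylsilyloxy)butyl]furan-2-yl}-4-[(4R)-1-hydroxy-4-(triethylsilyloxy)pentyl]hexahydro-2H-cyclopenta[b]furan-2,5-dione (cis-fused; mixture at C4 and at the carbinol carbon) | O=C1C(C(O)CC[C@@H](C)O[Si](CC)(CC)CC)[C@@H]2[C@H](C1)OC(=O)[C@H]2c1ccc(CC[C@@H](C)O[Si](C)(C)C(C)(C)C)o1 | intermediate
16 | (3R,3aS,6aS)-3-{5-[(3R)-3-(tert-butyldimethylsilyloxy)butyl]furan-2-yl}-4-[(4R)-4-(triethylsilyloxy)pentanoyl]hexahydro-2H-cyclopenta[b]furan-2,5-dione (enolised 1,3-diketone) | O=C1C(C(=O)CC[C@@H](C)O[Si](CC)(CC)CC)[C@@H]2[C@H](C1)OC(=O)[C@H]2c1ccc(CC[C@@H](C)O[Si](C)(C)C(C)(C)C)o1 | intermediate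
17 | dilithium salt of the ring-opened 3-hydroxy diacid (lactone hydrolysed, cyclopentanone cleaved) | [Li+].[Li+].C[C@@H](O[Si](CC)(CC)CC)CCC(=O)C[C@@H]([C@@H](C(=O)[O-])c1ccc(CC[C@@H](C)O[Si](C)(C)C(C)(C)C)o1)[C@H](CC(=O)[O-])O | intermediate
18 | 2-[(2S,3S,4R)-4-{5-[(3R)-3-(tert-butyldimethylsilyloxy)butyl]furan-2-yl}-5-oxo-3-[(5R)-2-oxo-5-(triethylsilyloxy)hexyl]oxolan-2-yl]acetic acid | C[C@@H](O[Si](CC)(CC)CC)CCC(=O)C[C@@H]1[C@H](CC(=O)O)OC(=O)[C@H]1c1ccc(CC[C@@H](C)O[Si](C)(C)C(C)(C)C)o1 | intermediate
19 | 2-[(2S,3S,4R)-4-{5-[(3R)-3-(tert-butyldimethylsilyloxy)butyl]furan-2-yl}-3-[(5R)-5-hydroxy-2-oxohexyl]-5-oxooxolan-2-yl]acetic acid | C[C@@H](O)CCC(=O)C[C@@H]1[C@H](CC(=O)O)OC(=O)[C@H]1c1ccc(CC[C@@H](C)O[Si](C)(C)C(C)(C)C)o1 | intermediate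
20 | O-tert-butyldimethylsilyl ether of the lactone α-epimer of cordycicadin B (furyl trans to the neighbouring ring CH2; all other centres as in the target) | C[C@@H]1CCC(=O)C[C@@H]2[C@H](CC(=O)O1)OC(=O)[C@H]2c1ccc(CC[C@@H](C)O[Si](C)(C)C(C)(C)C)o1 | intermediate
21 | lithium enolate of the γ-lactone of 20 | [Li+].C[C@@H]1CCC(=O)C[C@@H]2[C@H](CC(=O)O1)OC([O-])=C2c1ccc(CC[C@@H](C)O[Si](C)(C)C(C)(C)C)o1 | intermediate
22 | O-tert-butyldimethylsilyl ether of cordycicadin B | C[C@@H]1CCC(=O)C[C@@H]2[C@H](CC(=O)O1)OC(=O)[C@@H]2c1ccc(CC[C@@H](C)O[Si](C)(C)C(C)(C)C)o1 | intermediate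
23 | cordycicadin B | C[C@@H]1CCC(=O)C[C@@H]2[C@H](CC(=O)O1)OC(=O)[C@@H]2c1ccc(CC[C@@H](C)O)o1 | target

**Summary**

Total step count: 13. Longest linear sequence: 11 steps (steps 1–4 and 7–13); steps 5–6 make the aldehyde branch.

Steps most likely to fail:

Step 7 (labelled step). What may go wrong: proton transfer from the enone or 1,2-addition instead of conjugate addition of the strongly basic dianion; equilibration of the first enolate before the aldehyde is captured; retro-aldol or base-induced double-bond migration of the transient enone (loss of the fusion stereocentre) during the DBU stage.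

Step 9. What may go wrong: attack of hydroxide at the side-chain carbonyl (deacylation) and, if cleavage of the stabilised diketonate is slow, β-elimination of the lactone carboxylate on prolonged exposure to base. Fallback that activates the diketone instead of forcing the conditions: from 16, chlorination at the doubly activated carbon with N-chlorosuccinimide gives the non-enolisable 2-chloro diketone F1. NaOMe in MeOH at −40 °C opens its ring by a fast retro-Claisen to the α-chloro keto methyl ester F2. Zn/NH4Cl removes the chlorine to give keto methyl ester F3, and Me3SnOH (1,2-dichloroethane, 80 °C) cleaves the methyl ester to return to 18.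

Step 11. What may go wrong: oligomerisation in place of medium-ring closure, and base-induced β-elimination of the lactone carboxylate from the activated acyl group. Fallback that isolates an activated ester and cyclises it under acid catalysis without amine base: from 19, addition of the acid to ethoxyacetylene ([RuCl2(p-cymene)]2 cat., toluene, rt) gives the 1-ethoxyvinyl ester F4. Camphorsulfonic acid (cat.) in toluene at high dilution (50 °C) then transfers the acyl group to the secondary alcohol, returning to 20.

Further compounds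
F1 | step 9 | 4-chloro derivative of diketone 16 (chlorine on the carbon between the two ketones) | O=C1C(Cl)(C(=O)CC[C@@H](C)O[Si](CC)(CC)CC)[C@@H]2[C@H](C1)OC(=O)[C@H]2c1ccc(CC[C@@H](C)O[Si](C)(C)C(C)(C)C)o1
F2 | step 9 | methyl ester of 18 carrying chlorine on the CH between the lactone ring and the ketone | C[C@@H](O[Si](CC)(CC)CC)CCC(=O)C(Cl)[C@@H]1[C@H](CC(=O)OC)OC(=O)[C@H]1c1ccc(CC[C@@H](C)O[Si](C)(C)C(C)(C)C)o1
F3 | step 9 | methyl ester of 18 | C[C@@H](O[Si](CC)(CC)CC)CCC(=O)C[C@@H]1[C@H](CC(=O)OC)OC(=O)[C@H]1c1ccc(CC[C@@H](C)O[Si](C)(C)C(C)(C)C)o1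
F4 | step 11 | 1-ethoxyvinyl ester of hydroxy acid 19 | C[C@@H](O)CCC(=O)C[C@@H]1[C@H](CC(=O)OC(=C)OCC)OC(=O)[C@H]1c1ccc(CC[C@@H](C)O[Si](C)(C)C(C)(C)C)o1
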